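**Strategy.** The five-membered ring of the indenone (ring B: C1, C2, C3, C3a, C7a) is disconnected at C1–C2 and C3–C3a. This splits the target into an ortho-bromobenzaldehyde (C1 as CHO on C7a, Br on C3a, the C4 formyl group masked as a dioxolane) and the unsymmetrical alkyne 3-(prop-1-ynyl)guaiazulene (C2 and C3). One palladium-catalysed Larock annulation joins them: the aryl group adds to the methyl-bearing alkyne carbon, the alkenylpalladium closes onto the C7-methyl-flanked aldehyde, and β-hydride elimination sets the C1 ketone. The feature exploited is the C2=C3 alkene with a small (methyl) and a large (peri-methylated azulenyl) substituent, flanked by carbonyl C1 and arene carbon C3a.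

Key step: step 6

Remark: the target has no stereocentre and no stereogenic double bond, so no stereocontrol is required; guaiazulene and 3-iodo-4-methylbenzaldehyde are taken as purchasable.

Step 1
Reactants: 1 3-iodo-4-methylbenzaldehyde
Product: 2 2-(3-iodo-4-methylphenyl)-1,3-dioxolane
Conditions: HOCH2CH2OH, p-TsOH·H2O (cat.), toluene, reflux (Dean–Stark)
Reagents that add atoms: ethylene glycol, OCCO
Why: Acid-catalysed acetalisation with azeotropic removal of water protects the formyl group, which then serves as an oxygen directing group and later becomes the C4 formyl group of the target.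

Step 2
Reactants: 2 2-(3-iodo-4-methylphenyl)-1,3-dioxolane
Product: 4 2-(2-bromo-3-iodo-4-methylphenyl)-1,3-dioxolane, via aryllithium 3 (not isolated)
Conditions: LiN(i-Pr)2, THF, −78 °C; then BrCCl2CCl2Br, −78 °C to rt
Reagents that add atoms: 1,2-dibromo-1,1,2,2-tetrachloroethane, BrC(Cl)(Cl)C(Cl)(Cl)Br
Why: Directed ortho-metalation should remove the C2–H selectively, because it lies between the coordinating dioxolane and the acidifying iodine, and the aryllithium is then brominated by the positive-bromine donor.

Step 3
Reactants: 4 2-(2-bromo-3-iodo-4-methylphenyl)-1,3-dioxolane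
Product: 7 2-bromo-3-(1,3-dioxolan-2-yl)-6-methylbenzaldehyde, via arylmagnesium chloride 5 (not isolated), via magnesium hemiaminal alkoxide 6 (not isolated)
Conditions: i-PrMgCl·LiCl, THF, −40 °C; then DMF, −40 °C to rt; H2O work-up
Reagents that add atoms: N,N-dimethylformamide, CN(C)C=O
Why: Iodine–magnesium exchange is much faster than bromine–magnesium exchange, so only the iodine-bearing carbon is metalated, and Bouveault formylation with DMF gives the aldehyde while the ortho-bromo Grignard reagent is kept cold to avoid aryne formation.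

Step 4
Reactants: 8 guaiazulene [1,4-dimethyl-7-(propan-2-yl)azulene]
Product: 9 3-acetylguaiazulene [1-[3,8-dimethyl-5-(propan-2-yl)azulen-1-yl]ethan-1-one]
Conditions: Ac2O, SnCl4, CH2Cl2, 0 °C
Reagents that add atoms: acetic anhydride, CC(=O)OC(C)=O
Why: Friedel–Crafts acylation of the strongly nucleophilic five-membered ring of the azulene should occur at C3, the only free position next to the ring fusion (C1 carries a methyl group).

Step 5
Reactants: 9 3-acetylguaiazulene
Product: 11 3-(prop-1-yn-1-yl)guaiazulene [1,4-dimethyl-7-(propan-2-yl)-3-(prop-1-yn-1-yl)azulene], via diazoalkene 10 (not isolated)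
Conditions: Me3SiCHN2, n-BuLi, THF, −78 °C; then 9, −78 °C to reflux
Reagents that add atoms: (trimethylsilyl)diazomethane, C[Si](C)(C)C=[N+]=[N-]
Why: Colvin rearrangement: lithiated trimethylsilyldiazomethane adds to the aryl methyl ketone, Peterson-type loss of silanolate gives the diazoalkene, and loss of N2 gives an alkylidene carbene whose 1,2-aryl shift should deliver the methyl aryl alkyne.

Step 6
Reactants: 7 2-bromo-3-(1,3-dioxolan-2-yl)-6-methylbenzaldehyde; 11 3-(prop-1-yn-1-yl)guaiazulene
Product: 13 2-[3,8-dimethyl-5-(propan-2-yl)azulen-1-yl]-3,7-dimethyl-1-oxo-1H-indene-4-carbaldehyde, via dioxolane-protected indenone 12 (not isolated)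
Conditions: Pd(OAc)2 (5 mol %), Na2CO3, n-Bu4NCl, DMF, 100 °C; aqueous work-up; then crude 12, p-TsOH·H2O (cat.), THF–H2O, 50 °C
Reagents that add atoms: water, O
Why: Zerovalent palladium formed from Pd(OAc)2 inserts into the C–Br bond of 7, the arylpalladium bromide adds syn across alkyne 11 with the aryl carbon (C3a) going to the methyl-bearing carbon (C3) and palladium to the azulenyl-bearing carbon (C2), the alkenylpalladium then adds to the adjacent formyl group (C1), and β-hydride elimination from the palladium alkoxide gives the ketone while Na2CO3 returns zerovalent palladium. The closest known reaction is the Larock indenone annulation of ortho-halobenzaldehydes with internal alkynes. The five-membered ring B is closed by a 5-exo-trig addition of the C2–Pd bond onto the C1=O group; no stereocentre is created. The step needs regioselective insertion, which should be secured by the size difference between methyl and the peri-methylated guaiazulenyl group (the bulky group prefers the longer C–Pd bond) and sharpened by the two ortho substituents of the migrating aryl group. It also needs ring closure onto only one carbonyl, which is secured because the second formyl group is masked as the dioxolane. Acid-catalysed hydrolysis of crude 12 should then release the C4 formyl group.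

**Compound list**

1 | 3-iodo-4-methylbenzaldehyde | Cc1ccc(C=O)cc1I | starting material
2 | 2-(3-iodo-4-methylphenyl)-1,3-dioxolane | Cc1ccc(C2OCCO2)cc1I | intermediate
3 | [2-(1,3-dioxolan-2-yl)-6-iodo-5-methylphenyl]lithium (aryllithium) | Cc1ccc(C2OCCO2)c([Li])c1I | intermediate
4 | 2-(2-bromo-3-iodo-4-methylphenyl)-1,3-dioxolane | Cc1ccc(C2OCCO2)c(Br)c1I | intermediate
5 | [2-bromo-3-(1,3-dioxolan-2-yl)-6-methylphenyl]magnesium chloride (arylmagnesium chloride) | Cc1ccc(C2OCCO2)c(Br)c1[Mg]Cl | intermediate
6 | chloromagnesium (dimethylamino)[2-bromo-3-(1,3-dioxolan-2-yl)-6-methylphenyl]methanolate (magnesium hemiaminal alkoxide) | CN(C)C(O[Mg]Cl)c1c(C)ccc(C2OCCO2)c1Br | intermediate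
7 | 2-bromo-3-(1,3-dioxolan-2-yl)-6-methylbenzaldehyde | O=Cc1c(C)ccc(C2OCCO2)c1Br | intermediate
8 | guaiazulene [1,4-dimethyl-7-(propan-2-yl)azulene] | c1cc(C)c2cc(C(C)C)ccc(C)c1-2 | starting material
9 | 3-acetylguaiazulene [1-[3,8-dimethyl-5-(propan-2-yl)azulen-1-yl]ethan-1-one] | CC(=O)c1cc(C)c2cc(C(C)C)ccc(C)c1-2 | intermediate
10 | 3-(1-diazoprop-1-en-2-yl)-1,4-dimethyl-7-(propan-2-yl)azulene (diazoalkene) | CC(=C=[N+]=[N-])c1cc(C)c2cc(C(C)C)ccc(C)c1-2 | intermediate
11 | 3-(prop-1-yn-1-yl)guaiazulene [1,4-dimethyl-7-(propan-2-yl)-3-(prop-1-yn-1-yl)azulene] | CC#Cc1cc(C)c2cc(C(C)C)ccc(C)c1-2 | intermediate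
12 | 2-[3,8-dimethyl-5-(propan-2-yl)azulen-1-yl]-4-(1,3-dioxolan-2-yl)-3,7-dimethyl-1H-inden-1-one (dioxolane-protected indenone) | CC1=C(c2cc(C)c3cc(C(C)C)ccc(C)c2-3)C(=O)c2c(C)ccc(C3OCCO3)c21 | intermediate
13 | 2-[3,8-dimethyl-5-(propan-2-yl)azulen-1-yl]-3,7-dimethyl-1-oxo-1H-indene-4-carbaldehyde | CC1=C(c2cc(C)c3cc(C(C)C)ccc(C)c2-3)C(=O)c2c(C)ccc(C=O)c21 | target

**Step count.** Total steps: 6. Longest linear sequence: 4 steps (steps 1, 2, 3 and 6); the alkyne branch (steps 4 and 5) joins at step 6.

**Steps most likely to fail**

Step 6 (key annulation). The alkyne may insert with the opposite orientation, because the electron-donating azulenyl group polarises the triple bond against the steric preference. The arylpalladium intermediate may also attack the nucleophilic azulene ring directly instead of the alkyne. The fallback sets out from 7 and fixes the regiochemistry with silicon. The same annulation conditions with 1-(trimethylsilyl)propyne should give 4-(1,3-dioxolan-2-yl)-3,7-dimethyl-2-(trimethylsilyl)-1H-inden-1-one F1, since the silyl group reliably ends up next to the carbonyl group. Ipso-iododesilylation with ICl (CH2Cl2, −78 to 0 °C) should give 4-(1,3-dioxolan-2-yl)-2-iodo-3,7-dimethyl-1H-inden-1-one F2. A direct C3–H coupling of guaiazulene 8 with F2 (Pd(OAc)2, KOAc, ethylbenzene, 130 °C), modelled on the palladium-catalysed C–H arylation of guaiazulene, then attaches the azulenyl group. This comes back to the route at 12, which is hydrolysed as in step 6.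

Step 2 (ortho-metalation next to iodine). Deprotonation may be incomplete, or the ortho-iodoaryllithium may lose LiI to form an aryne before the bromine donor is added. The fallback sets out from 2 and installs the formyl group before the bromine, in one pot. Iodine–lithium exchange (n-BuLi, THF, −78 °C) gives [5-(1,3-dioxolan-2-yl)-2-methylphenyl]lithium F3. Addition of N-formyl-N,N′,N′-trimethylethylenediamine converts it into the lithium α-amino alkoxide F4. A second charge of n-BuLi (−20 °C) should lithiate the ring carbon between the two oxygen directing groups to give the ortho-lithiated α-amino alkoxide F5, although lateral lithiation of the methyl group is a possible competitor here. BrCCl2CCl2Br followed by aqueous work-up then returns the route at 7, bypassing steps 2 and 3.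

Step 5 (Colvin rearrangement). The acetyl group may be enolised by the basic reagent, or addition to the electron-rich, peri-hindered carbonyl group may be too slow. The fallback sets out from 8 and builds the alkyne from an aldehyde that cannot enolise. Vilsmeier–Haack formylation (POCl3, DMF, 0 °C to rt; aq NaOH) should give 3,8-dimethyl-5-(propan-2-yl)azulene-1-carbaldehyde F6. Corey–Fuchs olefination (CBr4, PPh3, Zn, CH2Cl2, rt) gives 3-(2,2-dibromoethenyl)-1,4-dimethyl-7-(propan-2-yl)azulene F7. Treatment with n-BuLi (2 equiv, THF, −78 °C) gives the lithium acetylide F8, which MeI methylates in the same flask. This comes back to the route at 11.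

**Further compounds**

F1 | step 6 | 4-(1,3-dioxolan-2-yl)-3,7-dimethyl-2-(trimethylsilyl)-1H-inden-1-one | CC1=C([Si](C)(C)C)C(=O)c2c(C)ccc(C3OCCO3)c21
F2 | step 6 | 4-(1,3-dioxolan-2-yl)-2-iodo-3,7-dimethyl-1H-inden-1-one | CC1=C(I)C(=O)c2c(C)ccc(C3OCCO3)c21
F3 | step 2 | [5-(1,3-dioxolan-2-yl)-2-methylphenyl]lithium | Cc1ccc(C2OCCO2)cc1[Li]
F4 | step 2 | lithium {[2-(dimethylamino)ethyl](methyl)amino}[5-(1,3-dioxolan-2-yl)-2-methylphenyl]methanolate | CN(C)CCN(C)C(O[Li])c1cc(C2OCCO2)ccc1C
F5 | step 2 | lithium {[2-(dimethylamino)ethyl](methyl)amino}[3-(1,3-dioxolan-2-yl)-2-lithio-6-methylphenyl]methanolate | CN(C)CCN(C)C(O[Li])c1c([Li])c(C2OCCO2)ccc1C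
F6 | step 5 | 3,8-dimethyl-5-(propan-2-yl)azulene-1-carbaldehyde | O=Cc1cc(C)c2cc(C(C)C)ccc(C)c1-2
F7 | step 5 | 3-(2,2-dibromoethenyl)-1,4-dimethyl-7-(propan-2-yl)azulene | BrC(Br)=Cc1cc(C)c2cc(C(C)C)ccc(C)c1-2
F8 | step 5 | lithium [3,8-dimethyl-5-(propan-2-yl)azulen-1-yl]acetylide | [Li]C#Cc1cc(C)c2cc(C(C)C)ccc(C)c1-2
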